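The central benzene ring carries OMe at C1, C2, C4 and C5 and the indol-3-yl groups at C3 and C6. C3 and C6 are each flanked by two oxygen-bearing carbons, the 1,3-relationship that a Claisen condensation leaves behind. Cutting C2–C3 and C1–C6 at the dihydroxyquinone oxidation level gives dimethyl oxalate (C1–C2) and an unsymmetrical 1,4-bis(indol-3-yl)butane-2,3-dione (C3 to C6) that bears the 5-allyloxy and 6-prenyl indoles. One base-mediated operation forges both bonds and closes the fully oxygenated carbocycle. The diketone comes from two indolylmagnesium openings of a C4 bis-epoxide and oxidation of the diol; reductive methylation and deallylation finish the synthesis.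

Key step: step 6

Remark: bis-epoxide 5 is used as its racemate, so 7 and 9 are racemic; the SMILES show the (S,S) series and both stereocentres are erased in step 5.
Remark: the indole N–H groups stay unprotected throughout, since N-oxalylation in step 6 is reversed by methoxide and no deprotection step is then needed.

Step 1
Reactants: 1 6-bromo-1H-indole
Product: 2 6-(3-methylbut-2-en-1-yl)-1H-indole
Conditions: tributyl(3-methylbut-2-en-1-yl)stannane (1.3 eq), Pd(PPh3)4 (5 mol%), DMF, 100 °C, Ar
Reagents that add atoms: tributyl(3-methylbut-2-en-1-yl)stannane, CCCC[Sn](CCCC)(CCCC)CC=C(C)C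
Why: Stille cross-coupling of the aryl bromide with the allylic stannane tolerates the free indole N–H and, with Pd(PPh3)4 in DMF, should deliver the linear prenyl group by coupling at the unsubstituted allyl terminus.

Step 2
Reactants: 3 1H-indol-5-ol
Product: 4 5-(allyloxy)-1H-indole
Conditions: allyl bromide (1.1 eq), K2CO3 (1.5 eq), acetone, reflux
Reagents that add atoms: allyl bromide, C=CCBr
Why: Williamson ether synthesis in which K2CO3 ionises only the phenol (far more acidic than the indole N–H), so alkylation should occur at oxygen alone.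

Step 3
Reactants: 2 6-(3-methylbut-2-en-1-yl)-1H-indole; 5 (2S*,2'S*)-2,2'-bioxirane
Product: 7 (1S*)-2-[6-(3-methylbut-2-en-1-yl)-1H-indol-3-yl]-1-[(2S*)-oxiran-2-yl]ethan-1-ol, via [6-(3-methylbut-2-en-1-yl)indol-1-yl]magnesium bromide 6 (not isolated)
Conditions: EtMgBr (1.05 eq), Et2O/toluene, 0 °C to rt; then 5 (4 eq), 0 °C to rt; pH 7 buffer
Reagents that add atoms: none
Why: N-Magnesiated indoles attack epoxides through C3 at the unhindered CH2 terminus (the classical tryptophol-type epoxide opening), the fourfold excess of 5 should limit reaction to one oxirane, and both stereocentres are inherited unchanged from 5 because no bond to them is broken.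

Step 4
Reactants: 7 (1S*)-2-[6-(3-methylbut-2-en-1-yl)-1H-indol-3-yl]-1-[(2S*)-oxiran-2-yl]ethan-1-ol; 4 5-(allyloxy)-1H-indole
Product: 9 (2S*,3S*)-1-[5-(allyloxy)-1H-indol-3-yl]-4-[6-(3-methylbut-2-en-1-yl)-1H-indol-3-yl]butane-2,3-diol, via [5-(allyloxy)indol-1-yl]magnesium bromide 8 (not isolated)
Conditions: 4 (3 eq), EtMgBr (3 eq), Et2O/toluene, 0 °C to rt; then 7 (1 eq), rt to 45 °C; pH 7 buffer
Reagents that add atoms: none
Why: The same C3-selective epoxide opening by an indolylmagnesium bromide, run with excess 8 to cover the O–H and N–H protons of 7, should open the remaining oxirane at its CH2 carbon and leave the two carbinol centres with the configuration inherited from 5.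

Step 5
Reactants: 9 (2S*,3S*)-1-[5-(allyloxy)-1H-indol-3-yl]-4-[6-(3-methylbut-2-en-1-yl)-1H-indol-3-yl]butane-2,3-diol
Product: 10 1-[5-(allyloxy)-1H-indol-3-yl]-4-[6-(3-methylbut-2-en-1-yl)-1H-indol-3-yl]butane-2,3-dione
Conditions: 2-iodoxybenzoic acid (IBX, 3 eq), DMSO, rt, Ar
Reagents that add atoms: none
Why: IBX oxidation of a 1,2-diol proceeds through the α-ketol to the 1,2-diketone without glycol C–C cleavage and at room temperature should spare the alkenes, the allyl ether and the indole rings, erasing both stereocentres.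

Step 6
Reactants: 10 1-[5-(allyloxy)-1H-indol-3-yl]-4-[6-(3-methylbut-2-en-1-yl)-1H-indol-3-yl]butane-2,3-dione; 11 dimethyl oxalate
Product: 13 3-[5-(allyloxy)-1H-indol-3-yl]-2,5-dihydroxy-6-[6-(3-methylbut-2-en-1-yl)-1H-indol-3-yl]cyclohexa-2,5-diene-1,4-dione, via open-chain oxalyl diketone 12 (not isolated)
Conditions: 11 (3 eq), NaOMe (6 eq), THF/MeOH, slow addition of 10 at 0 °C, then 50 °C, Ar; 1 M HCl
Reagents that add atoms: none
Why: Proposed new method: methoxide turns the enolised 1,2-diketone into its enolate, whose indolyl-bearing carbon C3 is C-acylated by the non-enolisable dimethyl oxalate (crossed Claisen) to give 12; the enolate at the second indolylmethylene C6 then adds to the remaining ester carbonyl C1, and the resulting cyclohexanetetraone tautomerises to the dihydroxyquinone, which is held as its dianion until acidification. The closest known reaction type is the double Claisen condensation of dialkyl oxalates with bis-enolisable ketones such as 1,3-diarylacetones, which closes cyclopentanetriones by the same two events. The one new ring, the carbocycle C1–C6, closes in the 6-exo-trig mode of a Dieckmann condensation (enolate carbon onto an ester C=O that lies outside the forming ring). No stereocentre is created, because 12 is enolised and the product ring is planar. The step needs chemoselectivity for crossed acylation over self-aldol condensation of 10 and for C- over O-cyclisation: slow addition of 10 into excess oxalate keeps the only strong electrophile non-enolisable, and O-acylated or lactone by-products can revert under methoxide and drain into the carbocyclic dianion, a doubly vinylogous carboxylate that is the thermodynamic sink. Deprotonation of the indole nitrogens is less favourable than enolisation of the diketone, and N-oxalyl indoles, if formed, are cleaved again by methoxide.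

Step 7
Reactants: 13 3-[5-(allyloxy)-1H-indol-3-yl]-2,5-dihydroxy-6-[6-(3-methylbut-2-en-1-yl)-1H-indol-3-yl]cyclohexa-2,5-diene-1,4-dione
Product: 15 5-(allyloxy)-3-[2,3,5,6-tetramethoxy-4-[6-(3-methylbut-2-en-1-yl)-1H-indol-3-yl]phenyl]-1H-indole, via tetrahydroxybenzene 14 (not isolated)
Conditions: Na2S2O4 (excess), THF/H2O, rt, Ar; solvent switch under Ar; then Me2SO4 (8 eq), K2CO3 (10 eq), degassed acetone, reflux
Reagents that add atoms: dimethyl sulfate, COS(=O)(=O)OC
Why: Reductive methylation of a quinone: dithionite reduces 13 to the air-sensitive tetrol 14, whose four phenolic O–H groups are then etherified by Me2SO4 under K2CO3 (Williamson conditions), a base too weak to ionise the indole N–H, so methylation should stay on oxygen.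

Step 8
Reactants: 15 5-(allyloxy)-3-[2,3,5,6-tetramethoxy-4-[6-(3-methylbut-2-en-1-yl)-1H-indol-3-yl]phenyl]-1H-indole
Product: 16 3-[2,3,5,6-tetramethoxy-4-[6-(3-methylbut-2-en-1-yl)-1H-indol-3-yl]phenyl]-1H-indol-5-ol
Conditions: Pd(PPh3)4 (5 mol%), morpholine (5 eq), THF, rt
Reagents that add atoms: none
Why: Tsuji–Trost deallylation in which zerovalent palladium ionises the aryl allyl ether to a π-allyl complex that morpholine captures, while the C-bound prenyl group, the methyl ethers and the indoles have no allylic leaving group and should be untouched.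

Compound list
1 | 6-bromo-1H-indole | Brc1ccc2cc[nH]c2c1 | starting material
2 | 6-(3-methylbut-2-en-1-yl)-1H-indole (6-prenylindole) | CC(C)=CCc1ccc2cc[nH]c2c1 | intermediate
3 | 1H-indol-5-ol (5-hydroxyindole) | Oc1ccc2[nH]ccc2c1 | starting material
4 | 5-(allyloxy)-1H-indole | C=CCOc1ccc2[nH]ccc2c1 | intermediate
5 | (2S*,2'S*)-2,2'-bioxirane (racemic 1,2:3,4-diepoxybutane, (S,S) enantiomer drawn) | C1O[C@@H]1[C@@H]1CO1 | starting material
6 | [6-(3-methylbut-2-en-1-yl)indol-1-yl]magnesium bromide (not isolated) | CC(C)=CCc1ccc2ccn([Mg]Br)c2c1 | intermediate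
7 | (1S*)-2-[6-(3-methylbut-2-en-1-yl)-1H-indol-3-yl]-1-[(2S*)-oxiran-2-yl]ethan-1-ol (racemic) | O[C@@H](Cc1c[nH]c2cc(CC=C(C)C)ccc12)[C@@H]1CO1 | intermediate
8 | [5-(allyloxy)indol-1-yl]magnesium bromide (not isolated) | C=CCOc1ccc2n([Mg]Br)ccc2c1 | intermediate
9 | (2S*,3S*)-1-[5-(allyloxy)-1H-indol-3-yl]-4-[6-(3-methylbut-2-en-1-yl)-1H-indol-3-yl]butane-2,3-diol (racemic) | O[C@@H](Cc1c[nH]c2cc(CC=C(C)C)ccc12)[C@@H](O)Cc1c[nH]c2ccc(OCC=C)cc12 | intermediate
10 | 1-[5-(allyloxy)-1H-indol-3-yl]-4-[6-(3-methylbut-2-en-1-yl)-1H-indol-3-yl]butane-2,3-dione (key-step precursor) | C=CCOc1ccc2[nH]cc(CC(=O)C(=O)Cc3c[nH]c4cc(CC=C(C)C)ccc34)c2c1 | intermediate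
11 | dimethyl oxalate | COC(=O)C(=O)OC | starting material
12 | methyl (3RS)-3-[5-(allyloxy)-1H-indol-3-yl]-6-[6-(3-methylbut-2-en-1-yl)-1H-indol-3-yl]-2,4,5-trioxohexanoate (not isolated; C3 is enolised and configurationally labile; acylation at the other methylene converges on 13) | COC(=O)C(=O)C(c1c[nH]c2ccc(OCC=C)cc12)C(=O)C(=O)Cc1c[nH]c2cc(CC=C(C)C)ccc12 | intermediate
13 | 3-[5-(allyloxy)-1H-indol-3-yl]-2,5-dihydroxy-6-[6-(3-methylbut-2-en-1-yl)-1H-indol-3-yl]cyclohexa-2,5-diene-1,4-dione (key-step product) | O=C1C(O)=C(c2c[nH]c3cc(CC=C(C)C)ccc23)C(=O)C(O)=C1c1c[nH]c2ccc(OCC=C)cc12 | intermediate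
14 | 3-[5-(allyloxy)-1H-indol-3-yl]-6-[6-(3-methylbut-2-en-1-yl)-1H-indol-3-yl]benzene-1,2,4,5-tetrol (not isolated) | Oc1c(O)c(-c2c[nH]c3ccc(OCC=C)cc23)c(O)c(O)c1-c1c[nH]c2cc(CC=C(C)C)ccc12 | intermediate
15 | 5-(allyloxy)-3-[2,3,5,6-tetramethoxy-4-[6-(3-methylbut-2-en-1-yl)-1H-indol-3-yl]phenyl]-1H-indole | COc1c(OC)c(-c2c[nH]c3ccc(OCC=C)cc23)c(OC)c(OC)c1-c1c[nH]c2cc(CC=C(C)C)ccc12 | intermediate
16 | 3-[2,3,5,6-tetramethoxy-4-[6-(3-methylbut-2-en-1-yl)-1H-indol-3-yl]phenyl]-1H-indol-5-ol | COc1c(OC)c(-c2c[nH]c3ccc(O)cc23)c(OC)c(OC)c1-c1c[nH]c2cc(CC=C(C)C)ccc12 | target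

Total steps: 8. Longest linear sequence: 7 (steps 1, 3, 4, 5, 6, 7, 8, from 1).

Steps most likely to fail

Step 6. The enolised diketone may condense with itself, O-acylation or lactone closure may fail to equilibrate to the carbocycle, or the electron-rich enolates may degrade oxidatively before ring closure. The fallback uses the established route to bis(indolyl)dihydroxyquinones and sets out from 4 and 2. Acid-promoted conjugate addition of 4 to 2,5-dichloro-1,4-benzoquinone (AcOH, rt), followed by reoxidation with 2,3-dichloro-5,6-dicyano-1,4-benzoquinone (DDQ), should give 2,5-dichloro-3-[5-(allyloxy)-1H-indol-3-yl]cyclohexa-2,5-diene-1,4-dione F1. A second addition of 2 under the same acid and DDQ regime should give 2,5-dichloro-3-[5-(allyloxy)-1H-indol-3-yl]-6-[6-(3-methylbut-2-en-1-yl)-1H-indol-3-yl]cyclohexa-2,5-diene-1,4-dione F2. NaOH in aqueous MeOH at reflux then replaces both vinylic chlorides by hydroxyl through addition–elimination, and the route is rejoined at 13.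

Step 3. The ambident N-magnesio indole may alkylate at nitrogen, MgBr2 from the Schlenk equilibrium may open the oxirane to a bromohydrin, and a second molecule of 6 may open the remaining oxirane. The fallback replaces the ambident nucleophile by a carbon-centred one and sets out from 2. C3-iodination and N-protection (I2, KOH, DMF; then Boc2O, DMAP, CH2Cl2) give tert-butyl 3-iodo-6-(3-methylbut-2-en-1-yl)-1H-indole-1-carboxylate F3. Iodine–magnesium exchange (i-PrMgCl·LiCl, THF, −40 °C) and CuI-catalysed (10 mol%) opening of excess 5 at CH2 give tert-butyl 3-[(2S*)-2-hydroxy-2-[(2S*)-oxiran-2-yl]ethyl]-6-(3-methylbut-2-en-1-yl)-1H-indole-1-carboxylate F4. F4 takes the place of 7 under the conditions of step 4 to give tert-butyl 3-[(2S*,3S*)-4-[5-(allyloxy)-1H-indol-3-yl]-2,3-dihydroxybutyl]-6-(3-methylbut-2-en-1-yl)-1H-indole-1-carboxylate F5. K2CO3 in MeOH removes the Boc group and the route is rejoined at 9.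

Step 7. The tetrol may be reoxidised by traces of air before it is alkylated, the four hindered phenols may be methylated incompletely, and the indole nitrogens may be methylated if the base is too strong. The fallback methylates at the quinone oxidation level first and sets out from 13. Me2SO4 and K2CO3 in acetone etherify the two acidic enolic hydroxyls to give 3-[5-(allyloxy)-1H-indol-3-yl]-2,5-dimethoxy-6-[6-(3-methylbut-2-en-1-yl)-1H-indol-3-yl]cyclohexa-2,5-diene-1,4-dione F6. Na2S2O4 reduces F6 to the far less air-sensitive 2-[5-(allyloxy)-1H-indol-3-yl]-3,6-dimethoxy-5-[6-(3-methylbut-2-en-1-yl)-1H-indol-3-yl]benzene-1,4-diol F7. Methylation of the two remaining phenols (Me2SO4, K2CO3, acetone) rejoins the route at 15.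

Further compounds
F1 | step 6 | 2,5-dichloro-3-[5-(allyloxy)-1H-indol-3-yl]cyclohexa-2,5-diene-1,4-dione | O=C1C=C(Cl)C(=O)C(c2c[nH]c3ccc(OCC=C)cc23)=C1Cl
F2 | step 6 | 2,5-dichloro-3-[5-(allyloxy)-1H-indol-3-yl]-6-[6-(3-methylbut-2-en-1-yl)-1H-indol-3-yl]cyclohexa-2,5-diene-1,4-dione | O=C1C(c2c[nH]c3cc(CC=C(C)C)ccc23)=C(Cl)C(=O)C(c2c[nH]c3ccc(OCC=C)cc23)=C1Cl
F3 | step 3 | tert-butyl 3-iodo-6-(3-methylbut-2-en-1-yl)-1H-indole-1-carboxylate | CC(C)=CCc1ccc2c(I)cn(C(=O)OC(C)(C)C)c2c1
F4 | step 3 | tert-butyl 3-[(2S*)-2-hydroxy-2-[(2S*)-oxiran-2-yl]ethyl]-6-(3-methylbut-2-en-1-yl)-1H-indole-1-carboxylate | O[C@@H](Cc1cn(C(=O)OC(C)(C)C)c2cc(CC=C(C)C)ccc12)[C@@H]1CO1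
F5 | step 3 | tert-butyl 3-[(2S*,3S*)-4-[5-(allyloxy)-1H-indol-3-yl]-2,3-dihydroxybutyl]-6-(3-methylbut-2-en-1-yl)-1H-indole-1-carboxylate | O[C@@H](Cc1cn(C(=O)OC(C)(C)C)c2cc(CC=C(C)C)ccc12)[C@@H](O)Cc1c[nH]c2ccc(OCC=C)cc12
F6 | step 7 | 3-[5-(allyloxy)-1H-indol-3-yl]-2,5-dimethoxy-6-[6-(3-methylbut-2-en-1-yl)-1H-indol-3-yl]cyclohexa-2,5-diene-1,4-dione | COC1=C(c2c[nH]c3cc(CC=C(C)C)ccc23)C(=O)C(OC)=C(c2c[nH]c3ccc(OCC=C)cc23)C1=O
F7 | step 7 | 2-[5-(allyloxy)-1H-indol-3-yl]-3,6-dimethoxy-5-[6-(3-methylbut-2-en-1-yl)-1H-indol-3-yl]benzene-1,4-diol | COc1c(O)c(-c2c[nH]c3ccc(OCC=C)cc23)c(OC)c(O)c1-c1c[nH]c2cc(CC=C(C)C)ccc12
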